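## Retrosynthetic overview

1. Target ⇐ phenol debenzylation and acetylation of the tertiary C1–OH of di-O-benzyl-1-hydroxypinoresinol (locants: C1 acetoxy bridgehead, C2 ArCH on C1, O3, C4, C5 bridgehead CH, C6 ArCH on C5, O7, C8; ring A = C1–C2–O3–C4–C5, ring B = C5–C6–O7–C8–C1).
2. Ring B (C6–O7 bond, C5–H) ⇐ cobalt-hydride hydroalkoxylation of a 2-aryl-4-arylidene-3-hydroxy-3-(hydroxymethyl)tetrahydrofuran.
3. Ring A and the tertiary C1–O bond ⇐ one-flask titanium–tartrate epoxidation / 5-endo epoxide opening of an achiral, C2-symmetric (E,E)-2,3-bis(arylidene)butane-1,4-diol (key C–O step; sets C1 and C2).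
4. Diene diol ⇐ AlH3 reduction ⇐ Stobbe condensation ⇐ Horner–Wadsworth–Emmons olefination, from O-benzylvanillin (used twice) and tetraethyl phosphonosuccinate.
5. Ring order: ring A first (step 4), ring B second (step 5).

Assumption: tetraethyl phosphonosuccinate is taken as an inexpensive stock reagent; the locants above are used for the same atoms in all precursors, and L-(+)-DIPT is diisopropyl (2R,3R)-tartrate.

## Route

Step 1
Reactants: 1 4-(benzyloxy)-3-methoxybenzaldehyde (O-benzylvanillin); 2 tetraethyl phosphonosuccinate [diethyl 2-(diethoxyphosphoryl)butanedioate]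
Product: 3 diethyl (2E)-2-[(4-benzyloxy-3-methoxyphenyl)methylidene]butanedioate
Conditions: NaH, THF, 0 °C → rt; aq. HCl work-up
Reagents that add atoms: none
Why: Horner–Wadsworth–Emmons olefination, in which the stabilised phosphonosuccinate anion adds reversibly to the aryl aldehyde and collapses through the less crowded oxaphosphetane to the (E)-arylidene succinate (aryl anti to the conjugated ester); no stereocentre is created.

Step 2
Reactants: 3 diethyl (2E)-2-[(4-benzyloxy-3-methoxyphenyl)methylidene]butanedioate; 1 4-(benzyloxy)-3-methoxybenzaldehyde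
Product: 5 (2E,3E)-2,3-bis[(4-benzyloxy-3-methoxyphenyl)methylidene]butanedioic acid monoethyl ester, via paraconate lactone 4 (not isolated)
Conditions: NaOEt, EtOH, reflux; then aq. HCl
Reagents that add atoms: none
Why: Stobbe condensation, in which the enolate of the saturated ester arm adds to the aldehyde, the alkoxide lactonises onto the conjugated ester to give 4, and irreversible E1cB ring opening to the carboxylate fixes the second arylidene with E geometry, giving the achiral (E,E)-diene skeleton with no stereocentre.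

Step 3
Reactants: 5 (2E,3E)-2,3-bis[(4-benzyloxy-3-methoxyphenyl)methylidene]butanedioic acid monoethyl ester
Product: 6 (2E,3E)-2,3-bis[(4-benzyloxy-3-methoxyphenyl)methylidene]butane-1,4-diol
Conditions: AlH3 (from LiAlH4 and AlCl3, 3:1), THF, 0 °C; aq. potassium sodium tartrate work-up
Reagents that add atoms: none
Why: Hydride reduction with electrophilic AlH3 converts both the carboxylic acid and the conjugated ester into primary allylic alcohols by 1,2-delivery, without conjugate reduction or loss of alkene geometry, and the benzyl ethers are inert.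

Step 4
Reactants: 6 (2E,3E)-2,3-bis[(4-benzyloxy-3-methoxyphenyl)methylidene]butane-1,4-diol
Product: 8 (2R,3S,4Z)-2-(4-benzyloxy-3-methoxyphenyl)-4-[(4-benzyloxy-3-methoxyphenyl)methylidene]-3-(hydroxymethyl)oxolan-3-ol, via epoxy diol 7 (not isolated)
Conditions: Ti(OiPr)4 (20 mol %), L-(+)-DIPT (24 mol %), TBHP (1.05 equiv), 4 Å MS, CH2Cl2, −25 °C then 0 °C; NaOH/brine work-up
Reagents that add atoms: tert-butyl hydroperoxide, CC(C)(C)OO
Why: Proposed new method: a desymmetrising epoxidative cycloetherification in which the titanium–tartrate complex epoxidises one of the two homotopic (E)-allylic alcohol units on the face dictated by L-(+)-DIPT (giving the (2S,3S)-epoxy alcohol 7 and thereby C1 as S), after which the titanium-bound epoxy alcohol, whose para-alkoxybenzylic C–O bond is strongly polarised, is opened in the same flask at that benzylic carbon by the second hydroxymethyl group in a 5-endo, invertive SN2-like attack that forms the C2–O3 bond of ring A with the aryl group cis to the new tertiary hydroxyl (C2 as R) and at the same time consumes the second allylic alcohol so that bis-epoxidation is shut down; the closest known reactions are the Sharpless–Katsuki asymmetric epoxidation, titanium-alkoxide-mediated C3-selective opening of 2,3-epoxy alcohols and acid-catalysed 5-endo cyclisation of 4-aryl-3,4-epoxybutan-1-ols to 2-aryl-3-hydroxytetrahydrofurans, which have not been merged on a 2,3-bis(arylidene)butane-1,4-diol.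

Step 5
Reactants: 8 (2R,3S,4Z)-2-(4-benzyloxy-3-methoxyphenyl)-4-[(4-benzyloxy-3-methoxyphenyl)methylidene]-3-(hydroxymethyl)oxolan-3-ol
Product: 9 (1S,2R,5R,6S)-2,6-bis(4-benzyloxy-3-methoxyphenyl)-3,7-dioxabicyclo[3.3.0]octan-1-ol (di-O-benzyl-1-hydroxypinoresinol)
Conditions: N,N'-bis(3,5-di-tert-butylsalicylidene)-1,2-cyclohexanediaminocobalt (C36H52CoN2O2, divalent cobalt, 5 mol %), N-fluoro-2,4,6-trimethylpyridinium triflate (1.5 equiv), (Me2SiH)2O (1.5 equiv), PhCF3, 0 °C → rt
Reagents that add atoms: none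
Why: Mukaiyama-type cobalt-hydride hydrogen-atom transfer / radical–polar crossover hydroalkoxylation, in which H adds to C5 to give the para-alkoxybenzylic radical at C6, oxidation gives the cation and the C8 hydroxyl closes ring B; only H delivery to the C5 face syn to the C1 hydroxyl leads to a species that can close to the obligatory cis-fused bicycle (C5 as R), and the cation is captured with the aryl group on the exo face (C6 as S), as in quinone-methide closures of pinoresinol-type lignans.

Step 6
Reactants: 9 (1S,2R,5R,6S)-2,6-bis(4-benzyloxy-3-methoxyphenyl)-3,7-dioxabicyclo[3.3.0]octan-1-ol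
Product: 10 (1S,2R,5R,6S)-2,6-bis(4-benzyloxy-3-methoxyphenyl)-3,7-dioxabicyclo[3.3.0]octan-1-yl acetate
Conditions: Ac2O (5 equiv), DMAP (0.5 equiv), Et3N, CH2Cl2, 40 °C
Reagents that add atoms: acetic anhydride, CC(=O)OC(C)=O
Why: Steglich-type nucleophilic catalysis, in which the N-acetylpyridinium ion acetylates the only free hydroxyl, the hindered tertiary C1–OH, with no change at any stereocentre.

Step 7
Reactants: 10 (1S,2R,5R,6S)-2,6-bis(4-benzyloxy-3-methoxyphenyl)-3,7-dioxabicyclo[3.3.0]octan-1-yl acetate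
Product: 11 1-acetoxypinoresinol [(1S,2R,5R,6S)-2,6-bis(4-hydroxy-3-methoxyphenyl)-3,7-dioxabicyclo[3.3.0]octan-1-yl acetate]
Conditions: H2 (1 atm), Pd/C (10 wt %), EtOAc, rt, stopped after uptake of 2 equiv H2
Reagents that add atoms: none
Why: Catalytic hydrogenolysis of aryl benzyl ethers over Pd/C in neutral ethyl acetate is far faster than cleavage of the dialkyl benzylic ethers of the furofuran and leaves the tertiary acetate and all four stereocentres untouched.

## Compound list

1 | 4-(benzyloxy)-3-methoxybenzaldehyde (O-benzylvanillin) | COc1cc(C=O)ccc1OCc1ccccc1 | starting material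
2 | tetraethyl phosphonosuccinate [diethyl 2-(diethoxyphosphoryl)butanedioate] | CCOC(=O)CC(C(=O)OCC)P(=O)(OCC)OCC | starting material
3 | diethyl (2E)-2-[(4-benzyloxy-3-methoxyphenyl)methylidene]butanedioate | CCOC(=O)C/C(=C\c1ccc(OCc2ccccc2)c(OC)c1)C(=O)OCC | intermediate
4 | ethyl 2-(4-benzyloxy-3-methoxyphenyl)-4-[(E)-(4-benzyloxy-3-methoxyphenyl)methylidene]-5-oxooxolane-3-carboxylate (paraconate lactone; racemic, both C2/C3 diastereomers, not isolated) | CCOC(=O)C1C(c2ccc(OCc3ccccc3)c(OC)c2)OC(=O)/C1=C/c1ccc(OCc2ccccc2)c(OC)c1 | intermediate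
5 | (2E,3E)-2,3-bis[(4-benzyloxy-3-methoxyphenyl)methylidene]butanedioic acid monoethyl ester | CCOC(=O)/C(=C/c1ccc(OCc2ccccc2)c(OC)c1)/C(C(=O)O)=C\c1ccc(OCc2ccccc2)c(OC)c1 | intermediate
6 | (2E,3E)-2,3-bis[(4-benzyloxy-3-methoxyphenyl)methylidene]butane-1,4-diol (achiral) | OC/C(=C/c1ccc(OCc2ccccc2)c(OC)c1)/C(CO)=C\c1ccc(OCc2ccccc2)c(OC)c1 | intermediate
7 | [(2S,3S)-3-(4-benzyloxy-3-methoxyphenyl)-2-[(1Z)-1-(4-benzyloxy-3-methoxyphenyl)-3-hydroxyprop-1-en-2-yl]oxiran-2-yl]methanol (epoxy diol, not isolated) | OC[C@@]1(O[C@H]1c1ccc(OCc2ccccc2)c(OC)c1)/C(CO)=C\c1ccc(OCc2ccccc2)c(OC)c1 | intermediate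
8 | (2R,3S,4Z)-2-(4-benzyloxy-3-methoxyphenyl)-4-[(4-benzyloxy-3-methoxyphenyl)methylidene]-3-(hydroxymethyl)oxolan-3-ol (aryl at C2 cis to the tertiary OH) | OC[C@]1(O)[C@@H](c2ccc(OCc3ccccc3)c(OC)c2)OC/C1=C/c1ccc(OCc2ccccc2)c(OC)c1 | intermediate
9 | (1S,2R,5R,6S)-2,6-bis(4-benzyloxy-3-methoxyphenyl)-3,7-dioxabicyclo[3.3.0]octan-1-ol (cis-fused, both aryl groups exo) | COc1cc([C@H]2OC[C@]3(O)[C@@H](c4ccc(OCc5ccccc5)c(OC)c4)OC[C@H]23)ccc1OCc1ccccc1 | intermediate
10 | (1S,2R,5R,6S)-2,6-bis(4-benzyloxy-3-methoxyphenyl)-3,7-dioxabicyclo[3.3.0]octan-1-yl acetate | COc1cc([C@H]2OC[C@]3(OC(C)=O)[C@@H](c4ccc(OCc5ccccc5)c(OC)c4)OC[C@H]23)ccc1OCc1ccccc1 | intermediate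
11 | 1-acetoxypinoresinol | COc1cc([C@H]2OC[C@]3(OC(C)=O)[C@@H](c4ccc(O)c(OC)c4)OC[C@H]23)ccc1O | target

## Totals and risk

Total step count: 7. Longest linear sequence: 7 steps (1 → 3 → 5 → 6 → 8 → 9 → 10 → 11; aldehyde 1 enters twice).

Three steps most likely to fail:

**Step 4 (the proposed new step).** The risks are bis-epoxidation before ring closure, titanium-mediated opening of 7 by isopropoxide or at the allylic C1 position, incomplete inversion at the benzylic carbon, and catalyst inhibition by the diol product (raise the Ti(OiPr)4 loading if so). The fallback uses known chemistry and decouples oxidation from ring closure. It sets out from 6. Monosilylation (NaH 1.0 equiv, then TBSCl 1.0 equiv, THF, 0 °C; unreacted 6 recycled) gives (2E,3E)-2,3-bis[(4-benzyloxy-3-methoxyphenyl)methylidene]-4-[(tert-butyldimethylsilyl)oxy]butan-1-ol F1. A conventional catalytic Sharpless asymmetric epoxidation of its single free allylic alcohol (Ti(OiPr)4 10 mol %, L-(+)-DIPT 12 mol %, TBHP, 4 Å MS, CH2Cl2, −25 °C) gives [(2S,3S)-3-(4-benzyloxy-3-methoxyphenyl)-2-[(1Z)-1-(4-benzyloxy-3-methoxyphenyl)-3-[(tert-butyldimethylsilyl)oxy]prop-1-en-2-yl]oxiran-2-yl]methanol F2. Buffered desilylation (TBAF, AcOH, THF, 0 °C) releases epoxy diol 7, which is cyclised in a separate acid-catalysed 5-endo epoxide opening (CSA 5 mol %, CH2Cl2, −40 °C). The fallback comes back to the route at 8.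

**Step 5.** The risks are hydrogen delivery to the wrong face of C5, ionisation of the tertiary allylic alcohol, and simple alkene reduction. The fallback replaces the radical–polar crossover by an ionic ring closure followed by reduction and sets out from 8. A 5-endo iodoetherification (I2, NaHCO3, MeCN, 0 °C) adds O7 to C6 and iodine to C5 in an anti sense, which places the aryl group exo. It gives (1S,2R,5S,6R)-2,6-bis(4-benzyloxy-3-methoxyphenyl)-5-iodo-3,7-dioxabicyclo[3.3.0]octan-1-ol F3. Radical deiodination (Bu3SnH, AIBN, toluene, 80 °C) delivers hydrogen to the bridgehead radical from the convex face. The fallback comes back to the route at 9.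

**Step 3.** The risks are sluggish reduction of the hindered, cross-conjugated carboxylate and partial conjugate reduction. The fallback changes the substrate to a diester and sets out from 5. O-Alkylation of the acid (EtI, K2CO3, DMF, rt) gives diethyl (2E,3E)-2,3-bis[(4-benzyloxy-3-methoxyphenyl)methylidene]butanedioate F4, which is reduced with iBu2AlH (5 equiv, CH2Cl2, −78 → 0 °C). The fallback comes back to the route at 6.

## Further compounds

F1 | step 4 | (2E,3E)-2,3-bis[(4-benzyloxy-3-methoxyphenyl)methylidene]-4-[(tert-butyldimethylsilyl)oxy]butan-1-ol | OC/C(=C/c1ccc(OCc2ccccc2)c(OC)c1)/C(CO[Si](C)(C)C(C)(C)C)=C\c1ccc(OCc2ccccc2)c(OC)c1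
F2 | step 4 | [(2S,3S)-3-(4-benzyloxy-3-methoxyphenyl)-2-[(1Z)-1-(4-benzyloxy-3-methoxyphenyl)-3-[(tert-butyldimethylsilyl)oxy]prop-1-en-2-yl]oxiran-2-yl]methanol | OC[C@@]1(O[C@H]1c1ccc(OCc2ccccc2)c(OC)c1)/C(CO[Si](C)(C)C(C)(C)C)=C\c1ccc(OCc2ccccc2)c(OC)c1
F3 | step 5 | (1S,2R,5S,6R)-2,6-bis(4-benzyloxy-3-methoxyphenyl)-5-iodo-3,7-dioxabicyclo[3.3.0]octan-1-ol | COc1cc([C@H]2OC[C@]3(O)[C@@H](c4ccc(OCc5ccccc5)c(OC)c4)OC[C@]23I)ccc1OCc1ccccc1
F4 | step 3 | diethyl (2E,3E)-2,3-bis[(4-benzyloxy-3-methoxyphenyl)methylidene]butanedioate | CCOC(=O)/C(=C/c1ccc(OCc2ccccc2)c(OC)c1)/C(C(=O)OCC)=C\c1ccc(OCc2ccccc2)c(OC)c1
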